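**Retrosynthetic overview** (numbering: ring A = C1 (quaternary, C15 methyl), C10, C11 (C20 methyl), C12, C13, C14; ten-membered ring = C1 to C10, C16 on C5; lactone = O–C7, C8, C17 (C18 methyl), C19)
- The plan rests on the three contiguous ring A centres C14(O)–C1(CH3)–C10(H): they are the ortho/endo pattern of a Diels–Alder adduct of an (E)-2-methyl enal (C2–C1=C10–C9) and a 1-oxy-3-silyloxy diene (C14 to C11).
- Ring A first: a catalytic enantioselective [4+2] forms C1–C14 and C10–C11; the C2 formyl and C9 oxymethyl arms then relay the stereochemistry outward.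
- C2 by alkynylation, oxidation and CBS reduction; C12 ketone to the C11 enol triflate, to C11=C12, to the epoxide directed by the C14 hydroxyl (second ring).
- C9 aldehyde plus an enantioenriched C5–C8 alkenyl bromide (C8–C9, Nozaki–Hiyama–Kishi); C8 methylene to ketone; an intramolecular Reformatsky reaction closes the γ-lactone (C17–C8, third ring).
- Ten-membered ring last: the C4–C5 bond between a Z alkenyl iodide (from the C3≡C4 alkyne) and a Z alkenylstannane (trans-hydrostannation of C5≡C6).

Key step: step 5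

Assumption: the sense of induction of the oxazaborolidinium catalyst is taken from the formyl C–H···O binding model for 2-methyl enals, which calls for the (R)-catalyst; the antipodal catalyst would be used if the sense proved opposite.
Convention: α is the face of ring A that carries O14 (also H10, C2 and the epoxide); β is the face of the C15 and C20 methyl groups and of C9. "As in the target" means the same spatial arrangement; the SMILES give each configuration explicitly.

**Step 1**
Reactants: 1 4-methoxybenzyl alcohol; 2 but-3-yn-2-one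
Product: 3 (E)-4-[(4-methoxybenzyl)oxy]but-3-en-2-one
Conditions: DABCO (10 mol%), CH2Cl2, 0 °C → rt
Reagents that add atoms: none
Why: Amine-catalysed oxa-Michael addition of the alcohol to the ynone should give the thermodynamically preferred E β-alkoxy enone.

**Step 2**
Reactants: 3 (E)-4-[(4-methoxybenzyl)oxy]but-3-en-2-one
Product: 5 (E)-1-[(4-methoxybenzyl)oxy]pent-1-en-3-one, via lithium dienolate 4 (not isolated)
Conditions: LiN(SiMe3)2, THF, −78 °C; MeI, −78 → −40 °C
Reagents that add atoms: iodomethane, CI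
Why: Kinetic deprotonation of the vinylogous ester at the α′ methyl group gives the cross-conjugated dienolate, whose C-alkylation brings in the future C20 methyl (α′-alkylation of a vinylogous ester).

**Step 3**
Reactants: 5 (E)-1-[(4-methoxybenzyl)oxy]pent-1-en-3-one
Product: 6 (1E,3Z)-1-[(4-methoxybenzyl)oxy]-3-(tert-butyldimethylsilyloxy)penta-1,3-diene
Conditions: t-BuMe2SiOTf, Et3N, Et2O, 0 °C
Reagents that add atoms: tert-butyldimethylsilyl trifluoromethanesulfonate, CC(C)(C)[Si](C)(C)OS(=O)(=O)C(F)(F)F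
Why: Soft enolisation of the ethyl ketone with silyl triflate and amine should give the Z silyl enol ether, which places the methyl group at the outer position of the diene terminus; the TBS enol ether is chosen because it must survive four later steps.

**Step 4**
Reactants: 7 (tert-butyldimethylsilyloxy)acetaldehyde; 8 2-(triphenylphosphoranylidene)propanal
Product: 9 (E)-4-(tert-butyldimethylsilyloxy)-2-methylbut-2-enal
Conditions: toluene, 80 °C
Reagents that add atoms: none
Why: Wittig reaction of the stabilised α-methyl formyl ylide with the unhindered aldehyde gives the E trisubstituted enal, which is too hindered to react further with the ylide.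

**Step 5**
Reactants: 6 (1E,3Z)-1-[(4-methoxybenzyl)oxy]-3-(tert-butyldimethylsilyloxy)penta-1,3-diene; 9 (E)-4-(tert-butyldimethylsilyloxy)-2-methylbut-2-enal
Product: 10 ring A cycloadduct (1R,2S,5S,6S)-4-(tert-butyldimethylsilyloxy)-6-[(tert-butyldimethylsilyloxy)methyl]-2-[(4-methoxybenzyl)oxy]-1,5-dimethylcyclohex-3-ene-1-carbaldehyde
Conditions: (R)-3,3-diphenyl-1-(2-methylphenyl)tetrahydro-1H,3H-pyrrolo[1,2-c][1,3,2]oxazaborole (20 mol%), HN(SO2CF3)2 (17 mol%), CH2Cl2, −78 → −40 °C
Reagents that add atoms: none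
Why: The protonated oxazaborolidine binds the formyl oxygen of 9 on the side of the formyl hydrogen (C–H···O contact to the ring oxygen), the s-trans enal lies over one phenyl group, and diene 6 adds to the open face in a concerted but asynchronous [4+2] cycloaddition. The closest known reaction type is the oxazaborolidinium-catalysed Diels–Alder reaction of 2-methylacrolein-type enals with 2-silyloxy and 1-alkoxy-3-silyloxy dienes. Ring A is closed by intermolecular cycloaddition, C10–C11 (leading bond) and C1–C14 forming across one face of each partner. C1 is fixed by the catalyst, C10 by the E geometry of the enal (suprafacial addition, C2 and C9 trans), C14 by the endo position of the formyl group (O14 cis to C2), and C11 by the Z enol ether terminus (methyl cis to O14; this centre is removed in step 11). The step needs regio-, endo and facial selectivity: the silyloxy group makes C11 the nucleophilic terminus and the formyl group makes C10 the electrophilic one, the bound formyl group overlaps with the diene in the endo mode, and the phenyl shield of the catalyst gives the face selection.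

**Step 6**
Reactants: 10 ring A cycloadduct; 11 ethynyltrimethylsilane
Product: 13 propargylic alcohols (C2 epimers; CHO of 10 converted into CH(OH)C≡CSiMe3), via lithium (trimethylsilyl)acetylide 12 (not isolated)
Conditions: 11, n-BuLi, THF, −78 °C; then 10, −78 °C; H2O
Reagents that add atoms: none
Why: 1,2-Addition of the lithium acetylide to the neopentyl aldehyde at low temperature leaves the silyl enol ether untouched, and the C2 epimers are carried on together because this centre is erased in step 7.

**Step 7**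
Reactants: 13 propargylic alcohols (C2 epimers)
Product: 14 ynone (C2 ketone)
Conditions: Dess–Martin periodinane, NaHCO3, CH2Cl2, 0 °C → rt
Reagents that add atoms: none
Why: Buffered Dess–Martin oxidation converts both epimers into one non-enolisable ynone and spares the silyl enol ether.

**Step 8**
Reactants: 14 ynone
Product: 15 propargylic alcohol with the target configuration at C2
Conditions: (S)-1-methyl-3,3-diphenyltetrahydro-1H,3H-pyrrolo[1,2-c][1,3,2]oxazaborole (1 equiv), catecholborane, toluene, −78 °C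
Reagents that add atoms: none
Why: Corey–Bakshi–Shibata reduction with the quaternary C1 as the large and the alkynyl group as the small substituent sets C2 by reagent control, and the substrate chelate model (C2=O with the C14 ether oxygen, hydride from the C15 side) predicts the same face.

**Step 9**
Reactants: 15 propargylic alcohol
Product: 16 C2 acetate
Conditions: Ac2O, DMAP, pyridine, CH2Cl2, rt
Reagents that add atoms: acetic anhydride, CC(=O)OC(C)=O
Why: DMAP-catalysed acetylation installs the final C2 acetate, which is hindered enough (neopentyl position) to be carried through the later steps.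

**Step 10**
Reactants: 16 C2 acetate
Product: 17 C12 ketone
Conditions: Bu4NF (1.05 equiv), AcOH, THF, −40 °C
Reagents that add atoms: none
Why: Fluoride cleaves the silyl enol ether much faster than the alkyl silyl ether or the alkynylsilane, and acetic acid protonates the enolate at C13 before the C14 ether can be expelled (buffered desilylation).

**Step 11**
Reactants: 17 C12 ketone
Product: 18 C11=C12 enol triflate
Conditions: (CF3SO2)2O, 2,6-di-tert-butyl-4-methylpyridine, CH2Cl2, −78 → 0 °C
Reagents that add atoms: trifluoromethanesulfonic anhydride, O=S(=O)(OS(=O)(=O)C(F)(F)F)C(F)(F)F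
Why: O-Triflation of the ketone and loss of the tertiary C11 proton from the triflyloxycarbenium ion gives the more substituted enol triflate (Stang enol triflate synthesis) without a C13 enolate, which would eliminate the C14 ether; the inductive effect of O14 also disfavours proton loss from C13.

**Step 12**
Reactants: 18 enol triflate
Product: 19 C11=C12 alkene
Conditions: Pd(OAc)2 (5 mol%), PPh3, Bu3N, HCO2H, DMF, 60 °C
Reagents that add atoms: none
Why: Palladium-catalysed formate reduction of the enol triflate (Cacchi conditions) replaces the triflate by hydrogen, the hindered propargylic acetate being much slower to ionise than the triflate is to add.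

**Step 13**
Reactants: 19 C11=C12 alkene
Product: 20 homoallylic alcohol (14α-OH)
Conditions: DDQ, CH2Cl2/pH 7 buffer, 0 °C
Reagents that add atoms: none
Why: Oxidative cleavage of the PMB ether by DDQ frees the C14 hydroxyl without touching the silyl groups, the acetate or the alkene.

**Step 14**
Reactants: 20 homoallylic alcohol
Product: 21 11α,12α-epoxy-14α-alcohol
Conditions: VO(acac)2 (5 mol%), t-BuOOH, CH2Cl2, 0 °C → rt
Reagents that add atoms: tert-butyl hydroperoxide, CC(C)(C)OO
Why: Vanadium-catalysed epoxidation is directed by the pseudoaxial homoallylic C14 hydroxyl, so oxygen is delivered to the α face and C11 and C12 are set cis to O14, the β face being blocked in addition by the axial C15 methyl.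

**Step 15**
Reactants: 21 epoxy alcohol
Product: 22 2,14-diacetate
Conditions: Ac2O, DMAP, pyridine, CH2Cl2, rt
Reagents that add atoms: acetic anhydride, CC(=O)OC(C)=O
Why: Acetylation installs the final C14 acetate and removes the free hydroxyl next to the epoxide.

**Step 16**
Reactants: 22 2,14-diacetate
Product: 23 C9 primary alcohol
Conditions: HF·pyridine, pyridine, THF, 0 °C → rt
Reagents that add atoms: none
Why: Buffered hydrogen fluoride removes the primary TBS ether and leaves the alkynylsilane, the acetates and the trisubstituted epoxide intact.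

**Step 17**
Reactants: 23 C9 primary alcohol
Product: 24 C9 aldehyde
Conditions: Dess–Martin periodinane, NaHCO3, CH2Cl2, 0 °C → rt
Reagents that add atoms: none
Why: Buffered Dess–Martin oxidation gives the aldehyde without epimerising C10.

**Step 18**
Reactants: 25 prop-2-yn-1-ol
Product: 26 tert-butyldiphenyl(prop-2-yn-1-yloxy)silane
Conditions: t-BuPh2SiCl, imidazole, CH2Cl2, rt
Reagents that add atoms: tert-butyl(chloro)diphenylsilane, CC(C)(C)[Si](Cl)(c1ccccc1)c1ccccc1
Why: Standard silylation; the TBDPS group at the future O16 is chosen to outlast the TES ether at O7.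

**Step 19**
Reactants: 27 acrolein
Product: 29 2-bromoacrolein, via 2,3-dibromopropanal 28 (not isolated)
Conditions: Br2, CH2Cl2, −78 °C; Et3N, −78 → 0 °C
Reagents that add atoms: bromine, BrBr
Why: Bromine addition to the enal followed by dehydrobromination of the acidic α-position gives the 2-bromo enal, which is used at once.

**Step 20**
Reactants: 26 tert-butyldiphenyl(prop-2-yn-1-yloxy)silane; 29 2-bromoacrolein
Product: 31 rac-2-bromo-6-(tert-butyldiphenylsilyloxy)hex-1-en-4-yn-3-ol, via lithium acetylide 30 (not isolated)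
Conditions: 26, n-BuLi, THF, −78 °C; then 29, −78 °C; H2O
Reagents that add atoms: none
Why: 1,2-Addition of the lithium acetylide to the enal joins C6 to C7.

**Step 21**
Reactants: 31 rac-enynol
Product: 32 2-bromo-6-(tert-butyldiphenylsilyloxy)hex-1-en-4-yn-3-one
Conditions: Dess–Martin periodinane, NaHCO3, CH2Cl2, 0 °C
Reagents that add atoms: none
Why: Mild oxidation of the doubly activated alcohol gives the cross-conjugated ketone, which is reduced without storage.

**Step 22**
Reactants: 32 bromo enynone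
Product: 33 (S)-2-bromo-6-(tert-butyldiphenylsilyloxy)hex-1-en-4-yn-3-ol
Conditions: (R)-1-methyl-3,3-diphenyltetrahydro-1H,3H-pyrrolo[1,2-c][1,3,2]oxazaborole (1 equiv), catecholborane, toluene, −78 °C
Reagents that add atoms: none
Why: Corey–Bakshi–Shibata reduction with the α-bromovinyl group as the large and the alkynyl group as the small substituent sets C7 by reagent control.

**Step 23**
Reactants: 33 (S)-enynol
Product: 34 (S)-triethylsilyl ether
Conditions: Et3SiCl, imidazole, CH2Cl2, 0 °C
Reagents that add atoms: chlorotriethylsilane, CC[Si](Cl)(CC)CC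
Why: Silylation gives an O7 ether that can later be removed in the presence of the TBDPS ether.

**Step 24**
Reactants: 24 C9 aldehyde; 34 (S)-triethylsilyl ether
Product: 35 C9 allylic alcohol (C8 exocyclic methylene; C7 OTES)
Conditions: CrCl2, NiCl2 (2 mol%), DMSO, rt
Reagents that add atoms: none
Why: Nozaki–Hiyama–Kishi coupling of the alkenyl bromide is non-basic, so the acetates, the epoxide and the epimerisable C10 survive, and Felkin–Anh addition anti to the quaternary C1 past the C10 hydrogen should set C9 as in the target.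

**Step 25**
Reactants: 35 C9 allylic alcohol
Product: 36 2,9,14-triacetate
Conditions: Ac2O, DMAP, pyridine, CH2Cl2, rt
Reagents that add atoms: acetic anhydride, CC(=O)OC(C)=O
Why: Acetylation installs the final C9 acetate.

**Step 26**
Reactants: 36 triacetate
Product: 37 C7 alcohol
Conditions: HF·pyridine, pyridine, THF, 0 °C
Reagents that add atoms: none
Why: The secondary TES ether is cleaved by buffered hydrogen fluoride much faster than the TBDPS ether or the alkynylsilane.

**Step 27**
Reactants: 37 C7 alcohol; 38 2-bromopropanoyl bromide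
Product: 39 C7 2-bromopropanoate (epimers at the bromo carbon)
Conditions: pyridine, CH2Cl2, −20 °C
Reagents that add atoms: none
Why: Acylation of the only free hydroxyl attaches C17, C18 and C19; the configuration of the bromo carbon is lost on enolate formation in step 29.

**Step 28**
Reactants: 39 C7 2-bromopropanoate
Product: 41 C8 ketone, via ozonide 40 (not isolated)
Conditions: O3, CH2Cl2, −78 °C (indicator dye); Me2S, −78 °C → rt
Reagents that add atoms: ozone, [O-][O+]=O
Why: Ozonolysis cleaves the only alkene in the molecule (the epoxide and the two alkynes react far more slowly) and unveils the C8 ketone under neutral conditions.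

**Step 29**
Reactants: 41 C8 ketone
Product: 42 γ-lactone (8-OH; 17-CH3 cis to 8-OH)
Conditions: SmI2 (2.2 equiv), THF, −78 °C; H2O
Reagents that add atoms: none
Why: SmI2 reduces the α-bromo ester far faster than the ketone and the samarium enolate adds to C8 within a chelate (intramolecular Reformatsky reaction, lactone closed through C17–C8), the C9 branch taking the position trans to the C7 alkynyl group and the C17 methyl the position cis to the new hydroxyl, so C8 and C17 are set from C7.

**Step 30**
Reactants: 42 γ-lactone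
Product: 43 iodoalkyne (C3≡C4–I)
Conditions: N-iodosuccinimide, AgNO3 (10 mol%), acetone, rt, dark
Reagents that add atoms: N-iodosuccinimide, O=C1CCC(=O)N1I
Why: Silver-catalysed iododesilylation converts the alkynylsilane directly into the iodoalkyne and does not affect the internal alkyne.

**Step 31**
Reactants: 43 iodoalkyne
Product: 44 Z alkenyl iodide (C3=C4)
Conditions: 2-nitrobenzenesulfonylhydrazide, Et3N, THF/i-PrOH, rt
Reagents that add atoms: none
Why: Diimide adds hydrogen cis to the polarised iodoalkyne faster than to the hindered internal C5≡C6 alkyne and gives the Z alkenyl iodide without hydrogenolysis of the C–I bond.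

**Step 32**
Reactants: 44 Z alkenyl iodide
Product: 45 C16 propargylic alcohol
Conditions: Bu4NF, AcOH, THF, 0 °C → rt
Reagents that add atoms: none
Why: Acetic acid-buffered fluoride removes the TBDPS ether without dehydroiodination of the alkenyl iodide or acetate migration.

**Step 33**
Reactants: 45 C16 propargylic alcohol
Product: 46 Z alkenylstannane (C5–SnBu3; C6–H)
Conditions: [Cp*RuCl]4 (Cp* = C5Me5; 2.5 mol%), Bu3SnH (slow addition), CH2Cl2, rt
Reagents that add atoms: tributylstannane, CCCC[SnH](CCCC)CCCC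
Why: In the ruthenium-catalysed trans-hydrostannation the free C16 hydroxyl hydrogen-bonds to the chloride ligand and steers tin to the proximal C5 while hydrogen is delivered trans to C6, so C7 and tin end up cis as the target's C5=C6 geometry requires.

**Step 34**
Reactants: 46 Z alkenylstannane
Product: 47 CNP0296793.1 (target)
Conditions: Cu(O2CC4H3S) (copper thiophene-2-carboxylate, 3 equiv), N-methylpyrrolidone, 0 °C → rt, 1 mM
Reagents that add atoms: none
Why: Copper-mediated Stille-type coupling (Liebeskind conditions) of the alkenylstannane with the alkenyl iodide proceeds with retention at both termini and closes the ten-membered ring through C4–C5 as the (3Z,5E)-diene; the palladium-free conditions avoid ionisation of the allylic acetate and lactone, and high dilution suppresses oligomerisation.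

**Compound list**
1 | 4-methoxybenzyl alcohol | COc1ccc(CO)cc1 | starting material
2 | but-3-yn-2-one | CC(=O)C#C | starting material
3 | (E)-4-[(4-methoxybenzyl)oxy]but-3-en-2-one | COc1ccc(CO/C=C/C(C)=O)cc1 | intermediate
4 | lithium (E)-4-[(4-methoxybenzyl)oxy]buta-1,3-dien-2-olate | COc1ccc(CO/C=C/C(=C)O[Li])cc1 | intermediate (not isolated)
5 | (E)-1-[(4-methoxybenzyl)oxy]pent-1-en-3-one | COc1ccc(CO/C=C/C(=O)CC)cc1 | intermediate
6 | (1E,3Z)-1-[(4-methoxybenzyl)oxy]-3-(tert-butyldimethylsilyloxy)penta-1,3-diene | COc1ccc(CO/C=C/C(O[Si](C)(C)C(C)(C)C)=C/C)cc1 | intermediate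
7 | (tert-butyldimethylsilyloxy)acetaldehyde | CC(C)(C)[Si](C)(C)OCC=O | starting material
8 | 2-(triphenylphosphoranylidene)propanal | CC(C=O)=P(c1ccccc1)(c1ccccc1)c1ccccc1 | starting material
9 | (E)-4-(tert-butyldimethylsilyloxy)-2-methylbut-2-enal | O=C/C(C)=C/CO[Si](C)(C)C(C)(C)C | intermediate
10 | ring A cycloadduct, (1R,2S,5S,6S)-4-(tert-butyldimethylsilyloxy)-6-[(tert-butyldimethylsilyloxy)methyl]-2-[(4-methoxybenzyl)oxy]-1,5-dimethylcyclohex-3-ene-1-carbaldehyde; in target numbering 1R,10S,11S,14S with C2 = CHO, C12=C13 enol ether | O=C[C@@]1(C)[C@@H](OCc2ccc(OC)cc2)C=C(O[Si](C)(C)C(C)(C)C)[C@@H](C)[C@@H]1CO[Si](C)(C)C(C)(C)C | intermediate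
11 | ethynyltrimethylsilane | C#C[Si](C)(C)C | starting material
12 | lithium (trimethylsilyl)acetylide | [Li]C#C[Si](C)(C)C | intermediate (not isolated)
13 | propargylic alcohols, both C2 epimers: 10 with CHO converted into CH(OH)C≡CSiMe3 | C[Si](C)(C)C#CC(O)[C@@]1(C)[C@@H](OCc2ccc(OC)cc2)C=C(O[Si](C)(C)C(C)(C)C)[C@@H](C)[C@@H]1CO[Si](C)(C)C(C)(C)C | intermediate
14 | ynone: 10 with CHO converted into C(=O)C≡CSiMe3 | C[Si](C)(C)C#CC(=O)[C@@]1(C)[C@@H](OCc2ccc(OC)cc2)C=C(O[Si](C)(C)C(C)(C)C)[C@@H](C)[C@@H]1CO[Si](C)(C)C(C)(C)C | intermediate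
15 | propargylic alcohol, C2 as in the target | C[Si](C)(C)C#C[C@@H](O)[C@@]1(C)[C@@H](OCc2ccc(OC)cc2)C=C(O[Si](C)(C)C(C)(C)C)[C@@H](C)[C@@H]1CO[Si](C)(C)C(C)(C)C | intermediate
16 | C2 acetate of 15 | C[Si](C)(C)C#C[C@@H](OC(C)=O)[C@@]1(C)[C@@H](OCc2ccc(OC)cc2)C=C(O[Si](C)(C)C(C)(C)C)[C@@H](C)[C@@H]1CO[Si](C)(C)C(C)(C)C | intermediate
17 | C12 ketone (C13 methylene; C11 methyl unchanged from 10) | C[Si](C)(C)C#C[C@@H](OC(C)=O)[C@@]1(C)[C@@H](OCc2ccc(OC)cc2)CC(=O)[C@@H](C)[C@@H]1CO[Si](C)(C)C(C)(C)C | intermediate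
18 | C11=C12 enol triflate (OTf on C12) | C[Si](C)(C)C#C[C@@H](OC(C)=O)[C@@]1(C)[C@@H](OCc2ccc(OC)cc2)CC(OS(=O)(=O)C(F)(F)F)=C(C)[C@@H]1CO[Si](C)(C)C(C)(C)C | intermediate
19 | C11=C12 alkene, 14α-OPMB | C[Si](C)(C)C#C[C@@H](OC(C)=O)[C@@]1(C)[C@@H](OCc2ccc(OC)cc2)CC=C(C)[C@@H]1CO[Si](C)(C)C(C)(C)C | intermediate
20 | homoallylic alcohol, 14α-OH | C[Si](C)(C)C#C[C@@H](OC(C)=O)[C@@]1(C)[C@@H](O)CC=C(C)[C@@H]1CO[Si](C)(C)C(C)(C)C | intermediate
21 | 11α,12α-epoxy-14α-alcohol; 1β-CH3, 1α-[CH(OAc)C≡CSiMe3], 10β-CH2OTBS | O[C@H]1C[C@H]2O[C@@]2(C)[C@H](CO[Si](C)(C)C(C)(C)C)[C@@]1(C)[C@H](OC(C)=O)C#C[Si](C)(C)C | intermediate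
22 | 2,14-diacetate of the epoxide, C9 OTBS | CC(=O)O[C@H]1C[C@H]2O[C@@]2(C)[C@H](CO[Si](C)(C)C(C)(C)C)[C@@]1(C)[C@H](OC(C)=O)C#C[Si](C)(C)C | intermediate
23 | C9 primary alcohol | CC(=O)O[C@H]1C[C@H]2O[C@@]2(C)[C@H](CO)[C@@]1(C)[C@H](OC(C)=O)C#C[Si](C)(C)C | intermediate
24 | C9 aldehyde | CC(=O)O[C@H]1C[C@H]2O[C@@]2(C)[C@H](C=O)[C@@]1(C)[C@H](OC(C)=O)C#C[Si](C)(C)C | intermediate
25 | prop-2-yn-1-ol | C#CCO | starting material
26 | tert-butyldiphenyl(prop-2-yn-1-yloxy)silane | C#CCO[Si](c1ccccc1)(c1ccccc1)C(C)(C)C | intermediate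
27 | acrolein | C=CC=O | starting material
28 | 2,3-dibromopropanal | O=CC(Br)CBr | intermediate (not isolated)
29 | 2-bromoacrolein | C=C(Br)C=O | intermediate
30 | lithium 3-(tert-butyldiphenylsilyloxy)prop-1-ynide | [Li]C#CCO[Si](c1ccccc1)(c1ccccc1)C(C)(C)C | intermediate (not isolated)
31 | rac-2-bromo-6-(tert-butyldiphenylsilyloxy)hex-1-en-4-yn-3-ol | C=C(Br)C(O)C#CCO[Si](c1ccccc1)(c1ccccc1)C(C)(C)C | intermediate
32 | 2-bromo-6-(tert-butyldiphenylsilyloxy)hex-1-en-4-yn-3-one | C=C(Br)C(=O)C#CCO[Si](c1ccccc1)(c1ccccc1)C(C)(C)C | intermediate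
33 | (S)-2-bromo-6-(tert-butyldiphenylsilyloxy)hex-1-en-4-yn-3-ol (C7 as in the target) | C=C(Br)[C@@H](O)C#CCO[Si](c1ccccc1)(c1ccccc1)C(C)(C)C | intermediate
34 | (S)-2-bromo-6-(tert-butyldiphenylsilyloxy)-3-(triethylsilyloxy)hex-1-en-4-yne | C=C(Br)[C@@H](O[Si](CC)(CC)CC)C#CCO[Si](c1ccccc1)(c1ccccc1)C(C)(C)C | intermediate
35 | coupling product: C9 OH (as in the target), C8 =CH2, C7 OTES, C5≡C6, C16 OTBDPS | CC(=O)O[C@H]1C[C@H]2O[C@@]2(C)[C@H]([C@@H](O)C(=C)[C@@H](O[Si](CC)(CC)CC)C#CCO[Si](c3ccccc3)(c3ccccc3)C(C)(C)C)[C@@]1(C)[C@H](OC(C)=O)C#C[Si](C)(C)C | intermediate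
36 | 2,9,14-triacetate, C7 OTES | CC(=O)O[C@H]1C[C@H]2O[C@@]2(C)[C@H]([C@@H](OC(C)=O)C(=C)[C@@H](O[Si](CC)(CC)CC)C#CCO[Si](c3ccccc3)(c3ccccc3)C(C)(C)C)[C@@]1(C)[C@H](OC(C)=O)C#C[Si](C)(C)C | intermediate
37 | C7 alcohol | CC(=O)O[C@H]1C[C@H]2O[C@@]2(C)[C@H]([C@@H](OC(C)=O)C(=C)[C@@H](O)C#CCO[Si](c3ccccc3)(c3ccccc3)C(C)(C)C)[C@@]1(C)[C@H](OC(C)=O)C#C[Si](C)(C)C | intermediate
38 | 2-bromopropanoyl bromide (racemic) | CC(Br)C(Br)=O | starting material
39 | C7 2-bromopropanoate | CC(=O)O[C@H]1C[C@H]2O[C@@]2(C)[C@H]([C@@H](OC(C)=O)C(=C)[C@@H](OC(=O)C(C)Br)C#CCO[Si](c3ccccc3)(c3ccccc3)C(C)(C)C)[C@@]1(C)[C@H](OC(C)=O)C#C[Si](C)(C)C | intermediate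
40 | ozonide of 39 (1,2,4-trioxolane at C8) | CC(=O)O[C@H]1C[C@H]2O[C@@]2(C)[C@H]([C@@H](OC(C)=O)C3(OCOO3)[C@@H](OC(=O)C(C)Br)C#CCO[Si](c4ccccc4)(c4ccccc4)C(C)(C)C)[C@@]1(C)[C@H](OC(C)=O)C#C[Si](C)(C)C | intermediate (not isolated)
41 | C8 ketone with C7 2-bromopropanoate | CC(=O)O[C@H]1C[C@H]2O[C@@]2(C)[C@H]([C@@H](OC(C)=O)C(=O)[C@@H](OC(=O)C(C)Br)C#CCO[Si](c3ccccc3)(c3ccccc3)C(C)(C)C)[C@@]1(C)[C@H](OC(C)=O)C#C[Si](C)(C)C | intermediate
42 | γ-lactone with C7, C8, C17 as in the target; C3≡C4–SiMe3, C5≡C6, C16 OTBDPS | CC(=O)O[C@H]1C[C@H]2O[C@@]2(C)[C@H]([C@@H](OC(C)=O)[C@@]3(O)[C@H](C#CCO[Si](c4ccccc4)(c4ccccc4)C(C)(C)C)OC(=O)[C@@H]3C)[C@@]1(C)[C@H](OC(C)=O)C#C[Si](C)(C)C | intermediate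
43 | iodoalkyne (C4–I) | CC(=O)O[C@H]1C[C@H]2O[C@@]2(C)[C@H]([C@@H](OC(C)=O)[C@@]3(O)[C@H](C#CCO[Si](c4ccccc4)(c4ccccc4)C(C)(C)C)OC(=O)[C@@H]3C)[C@@]1(C)[C@H](OC(C)=O)C#CI | intermediate
44 | (3Z)-alkenyl iodide | CC(=O)O[C@H]1C[C@H]2O[C@@]2(C)[C@H]([C@@H](OC(C)=O)[C@@]3(O)[C@H](C#CCO[Si](c4ccccc4)(c4ccccc4)C(C)(C)C)OC(=O)[C@@H]3C)[C@@]1(C)[C@H](OC(C)=O)/C=C\I | intermediate
45 | C16 propargylic alcohol | CC(=O)O[C@H]1C[C@H]2O[C@@]2(C)[C@H]([C@@H](OC(C)=O)[C@@]3(O)[C@H](C#CCO)OC(=O)[C@@H]3C)[C@@]1(C)[C@H](OC(C)=O)/C=C\I | intermediate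
46 | (Z)-C5-tributylstannyl alkene with the (3Z)-alkenyl iodide | CC(=O)O[C@H]1C[C@H]2O[C@@]2(C)[C@H]([C@@H](OC(C)=O)[C@@]3(O)[C@H](/C=C(CO)\[Sn](CCCC)(CCCC)CCCC)OC(=O)[C@@H]3C)[C@@]1(C)[C@H](OC(C)=O)/C=C\I | intermediate
47 | CNP0296793.1, (1R,2R,7S,8S,9R,10S,11S,12R,14S,17R,3Z,5E) in the numbering above | CC(=O)O[C@H]1C[C@H]2O[C@@]2(C)[C@@H]2[C@@H](OC(C)=O)[C@@]3(O)[C@H](/C=C(CO)\C=C/[C@@H](OC(C)=O)[C@@]12C)OC(=O)[C@@H]3C | target

**Step count and risks**
Total step count: 34. Longest linear sequence: 27 steps (steps 1–3, 5–17, 24–34).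

Most likely to fail:

1. Step 34 (ten-membered ring closure). The two alkenyl termini may not reach each other without transannular strain, so oligomerisation and protodestannylation can outrun cyclisation. The fallback closes the ring by metathesis at C3=C4 instead of coupling at C4–C5. It sets out from 42: HF·pyridine removes the TBDPS group and should give the propargylic alcohol F1. [Cp*RuCl]4 and Bu3SnH give the Z alkenylstannane F2, the hydroxyl-directed alkyne reacting before the silylalkyne. Copper-mediated coupling with iodoethene (copper thiophene-2-carboxylate, N-methylpyrrolidone) gives the C5-vinyl dienol F3. Bu4NF with AcOH removes the alkynyl silyl group and gives the terminal alkyne F4. Semihydrogenation (H2, Pd/CaCO3 poisoned with Pb(OAc)2, quinoline) gives the C3-vinyl triene F5. Ring-closing metathesis with the second-generation Hoveyda–Grubbs catalyst in dilute toluene should close C3=C4 as the ring-cis alkene with loss of ethene, and the route is rejoined at 47.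

2. Step 11 (regioselective enol triflate). Proton loss from the triflyloxycarbenium ion may occur at C13 as well as at C11, or the anhydride may attack the PMB ether. The fallback replaces enol triflate reduction by dehydration of the C12 alcohol. It sets out from 17: LiBH(s-Bu)3 at −78 °C attacks along the equatorial trajectory (the axial face is shielded by the axial C14 ether) and should give the axial C12 alcohol F6. Ph2S[OC(CF3)2Ph]2 (Martin sulfurane) then effects anti elimination with the antiperiplanar axial C11 hydrogen toward the more substituted alkene, and the route is rejoined at 19.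

3. Step 29 (Reformatsky lactonisation). Facial selectivity at the C8 ketone may be poor, or electron transfer to the α,α′-bis(acyloxy) ketone may expel an acyloxy group before the enolate adds. The fallback is a copper hydride reductive aldol cyclisation. It sets out from 37: ozonolysis (O3, then Me2S) gives the α-hydroxy ketone F7. Acryloyl chloride and i-Pr2NEt at −40 °C give the acrylate F8. [(Ph3P)CuH]6 in toluene reduces the acrylate in the conjugate sense and the copper enolate closes onto C8 through a chair transition state that places the methyl and hydroxyl groups cis, and the route is rejoined at 42.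

**Further compounds**
F1 | step 34 | 42 without the TBDPS group (C16 OH, alkynylsilane kept) | CC(=O)O[C@H]1C[C@H]2O[C@@]2(C)[C@H]([C@@H](OC(C)=O)[C@@]3(O)[C@H](C#CCO)OC(=O)[C@@H]3C)[C@@]1(C)[C@H](OC(C)=O)C#C[Si](C)(C)C
F2 | step 34 | (Z)-C5-tributylstannyl alkene with the alkynylsilane | CC(=O)O[C@H]1C[C@H]2O[C@@]2(C)[C@H]([C@@H](OC(C)=O)[C@@]3(O)[C@H](/C=C(CO)\[Sn](CCCC)(CCCC)CCCC)OC(=O)[C@@H]3C)[C@@]1(C)[C@H](OC(C)=O)C#C[Si](C)(C)C
F3 | step 34 | C5-vinyl dienol with the alkynylsilane | CC(=O)O[C@H]1C[C@H]2O[C@@]2(C)[C@H]([C@@H](OC(C)=O)[C@@]3(O)[C@H](/C=C(CO)\C=C)OC(=O)[C@@H]3C)[C@@]1(C)[C@H](OC(C)=O)C#C[Si](C)(C)C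
F4 | step 34 | C5-vinyl dienol with the terminal alkyne | CC(=O)O[C@H]1C[C@H]2O[C@@]2(C)[C@H]([C@@H](OC(C)=O)[C@@]3(O)[C@H](/C=C(CO)\C=C)OC(=O)[C@@H]3C)[C@@]1(C)[C@H](OC(C)=O)C#C
F5 | step 34 | metathesis precursor with vinyl groups at C3 and C5 | CC(=O)O[C@H]1C[C@H]2O[C@@]2(C)[C@H]([C@@H](OC(C)=O)[C@@]3(O)[C@H](/C=C(CO)\C=C)OC(=O)[C@@H]3C)[C@@]1(C)[C@H](OC(C)=O)C=C
F6 | step 11 | axial (α) C12 alcohol from 17 | C[Si](C)(C)C#C[C@@H](OC(C)=O)[C@@]1(C)[C@@H](OCc2ccc(OC)cc2)C[C@@H](O)[C@@H](C)[C@@H]1CO[Si](C)(C)C(C)(C)C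
F7 | step 29 | C8 ketone with free C7 hydroxyl | CC(=O)O[C@H]1C[C@H]2O[C@@]2(C)[C@H]([C@@H](OC(C)=O)C(=O)[C@@H](O)C#CCO[Si](c3ccccc3)(c3ccccc3)C(C)(C)C)[C@@]1(C)[C@H](OC(C)=O)C#C[Si](C)(C)C
F8 | step 29 | C8 ketone with C7 acrylate | CC(=O)O[C@H]1C[C@H]2O[C@@]2(C)[C@H]([C@@H](OC(C)=O)C(=O)[C@@H](OC(=O)C=C)C#CCO[Si](c3ccccc3)(c3ccccc3)C(C)(C)C)[C@@]1(C)[C@H](OC(C)=O)C#C[Si](C)(C)C
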